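## Numbering used throughout

Atoms (target numbering): five-ring C1(Me)–C2–C3–C4(OH)(i-Pr)–C5(H); seven-ring C5–C6(OAr)–C7–C8(Me)=C9–C10(=O)–C1.

Compounds: **1** silyloxy enone; **2** iodo enone; **3** methyl enone; **4** ethyl vinyl ether; **5** allyl iodide; **6** enolate after conjugate addition; **7** allyl ketone; **8** enolate of 7; **9** C8-methyl ketone; **10** bicyclic enol ether; **11** trans-hydrindanedione; **12** C4 carbinol; **13** diol; **14** 4-methoxybenzoyl chloride; **15** keto ester; **16** bis-silyl enol ether; **17** diiodomethane; **18** siloxycyclopropane; **19** chloro ketone; **20** target as its C4 silyl ether; **21** target.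

## Analysis of the target

The target is a daucane-type hydroazulene: a cyclopentane fused through the C1–C5 bond to a cycloheptenone, with a 4-methoxybenzoate on the C6 oxygen. The four stereocentres C1 (S), C4 (R), C5 (S) and C6 (S) are contiguous around C5. The ring fusion is trans (C1 methyl and H5 on opposite faces), the C4 hydroxyl lies on the face of the C1 methyl, and the C6 acyloxy group lies on the face of H5, trans to the C5–C4 bond. The sensitive groups are the tertiary C4 carbinol (dehydration in strong acid), the enone, and the C6 ester, which sits δ to the carbonyl through the enone, so deprotonation at C7 can expel it to give a dienone. The synthesis is hard because C1 is a quaternary centre wedged between the ketone and the fusion carbon of a trans-fused 5–7 system, and a seven-ring gives little conformational bias for setting C1, C5 and C6. A further trap is that any bicyclic intermediate with a ketone at C4 next to C5–H prefers the cis fusion at equilibrium, so C5 must never be equilibrated. The strategy rests on the position of the C10 carbonyl between quaternary C1 and the C9H=C8(Me) unit: if C9 is deleted, what remains is a cyclohexanone whose only enolisable α-carbon is the methyl-bearing C8. All four stereocentres can therefore be set on a trans-hydrindane chair and C9 inserted afterwards, which makes the seven-ring and the enone at once.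

## Retrosynthetic reasoning

**21 ⇒ 20.** Only the C4–O–Si bond is cut. The last step is a silyl ether cleavage that runs in dilute acid, because base is what the target tolerates least.

**20 ⇒ 16 + 17.** The C9–C10 and C8–C9 bonds are cut and C9 is excised, so the cycloheptenone contracts to the cyclohexanone enol ether 16 and C9 is traced to 17. The cut is made here because C1 is quaternary, so 16 is the only enol ether the ketone can form, and because C8 carries the methyl, so the ring-opening produces a tertiary radical and the methyl ends β to the carbonyl. What is gained is that all stereochemistry is handled on a six-ring and none in the ring-enlarging step. The forward reaction has to add a carbenoid to a hindered tetrasubstituted enol ether, break the shared cyclopropane bond and not the outer one, and lose the elements of hydrogen chloride toward C9 without disturbing the C6 ester.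

**16 ⇒ 15 ⇒ 13 + 14 ⇒ 12.** These are changes at oxygen only. Both silyl groups of 16 (enol ether and C4 ether) go on in one operation from 15. The ester C–O bond is cut to diol 13 and acid chloride 14, relying on secondary versus tertiary hydroxyl. 13 comes from silyl ether 12. The ester is introduced only after every organometallic step is over.

**12 ⇒ 11.** The C4–isopropyl bond is cut. Addition of an isopropyl nucleophile to the C4 ketone of 11 must take the face of H5, away from the axial C1 methyl that is 1,3 to C4, and must choose the cyclopentanone over the C10 ketone, which is flanked by quaternary C1 and by C8(H)Me.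

**11 ⇒ 9 (through 10).** The C3–C4 bond is cut as a C3=C4 alkene. Metathesis between the allyl group on C1 and the 1-ethoxyvinyl group on C5 of 9 closes the five-ring. Because the alkene partner is an enol ether, C4 arrives already oxygenated and hydrolysis of 10 gives the ketone with no oxidation step. The two arms are trans-diequatorial on the chair, so the trans fusion is the one the ground state closes to.

**9 ⇒ 7 (through 8).** The C8–methyl bond is cut. It is placed after the quaternary centre because 7 can then enolise in one direction only. The methyl also adds the hindrance at C10 that the later addition at C4 relies on. Its configuration is irrelevant.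

**7 ⇒ 3 + 4 + 5 (through 6).** The C4–C5 and C1–C2 bonds are cut in one three-component operation on enone 3. The acyl-anion equivalent from 4 adds to C5 anti to the C6 silyloxy group, and the enolate 6 so formed is allylated by 5 anti to the new C5 substituent. This sets C5 and the quaternary C1 relative to C6.

**3 ⇒ 2 ⇒ 1.** The C1–methyl bond is cut as an sp2–sp3 cross-coupling of iodo enone 2, which comes from 1 by α-iodination. Enone 1 supplies the C6 configuration for the whole route.

## Alternatives that were turned down

**Alternative 1: arene ring enlargement by an intramolecular Buchner reaction.** The C5–C1 and C5–C6 bonds are cut, which turns the seven-ring back into a benzene ring and leaves C5 as a carbene carbon in diazoketone A2, 1-diazo-4-(2-methoxy-4-methylphenyl)butan-2-one. In the forward sense a chiral dirhodium tetracarboxylate such as Rh2(S-PTTL)4, the tetrakis[N-phthaloyl-(S)-tert-leucinate], decomposes A2. Cyclopropanation of the arene across the ipso/ortho bond and norcaradiene opening give trienone A1, (8aR)-4-methoxy-6-methyl-3,8a-dihydroazulen-1(2H)-one.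
- For: on step count to the bicyclic skeleton this route is clearly stronger. A1 holds all ten ring carbons, the C8 methyl and oxygen at C4 and C10 a few steps from a simple arene, and its one stereocentre comes from a catalyst.
- Against: that stereocentre is C5, and its hydrogen in A1 is α to the C4 ketone and doubly allylic, so enolisation or a 1,5-hydrogen shift around the triene can erase it. The carbenoid can also choose between two ortho positions, aromatic substitution of the electron-rich ring, and insertion into the methoxy group. Everything that is hard about the target remains: C1 is trigonal and must become a quaternary centre trans to H5, C6 must be oxygenated selectively within a triene, and the C4 carbinol is still to be made.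
- Comparison: the chosen route spends more steps reaching the bicycle, but it fixes C1, C5 and C6 by substrate control on a chair before any sensitive unsaturation exists, and its ring-enlarging step needs no stereocontrol.

**Alternative 2: five-ring last by a SmI2 Barbier closure.** The C3–C4 bond is cut, leading to cycloheptanone A4, (2S,3S,4S)-4-(tert-butyldimethylsilyloxy)-2-(2-iodoethyl)-2-methyl-3-(2-methylpropanoyl)cycloheptan-1-one. In the forward sense SmI2 with HMPA turns the primary iodide into an organosamarium that adds to the isopropyl ketone, giving A3, (1R,3aS,8S,8aS)-8-(tert-butyldimethylsilyloxy)-1-hydroxy-3a-methyl-1-(propan-2-yl)octahydroazulen-4(1H)-one.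
- For: the last ring and the C4 carbinol form in one nearly neutral operation and the seven-ring is present from the start. The route never passes through a bicyclic C4 ketone whose C5–H could epimerise to the cis fusion. On that point it is stronger than the chosen route, which must carry dione 11 without equilibration.
- Against: A3 lacks both the C8 methyl and the C8=C9 bond, which cost about four further steps (dehydrogenation, conjugate methylation, second dehydrogenation) on a base-sensitive skeleton. A4 needs C1 and C5 set on an enantiopure silyloxycycloheptenone, for which there is neither a chiral-pool source nor the firm anti selectivities of a cyclohexenone half-chair. Divalent samarium also reduces the C10 ketone to a ketyl. The face of the C4 ketone attacked in the closure depends on the rotamer about C4–C5 and on chelation by the C6 oxygen, with no clear bias toward the hydroxyl cis to the C1 methyl.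
- Comparison: the chosen route sets C4 by intermolecular addition to a rigid trans-hydrindanone whose one face is blocked by the axial methyl, and it brings in the C8 methyl and the C8=C9 bond in the same operation that makes the seven-ring.

**Alternative 3: decalin to hydroazulene by a semipinacol 1,2-shift.** The C1–C5 bond is cut and C1 is rejoined to C6, which converts both rings into six-rings: the cis-fused decalin-4,6-diol 5-methanesulfonate A6 (target atom numbering, C10 as ethylene ketal). In the forward sense KOt-Bu forms the C6 alkoxide of A6. As the C6 carbonyl develops, C1 migrates from C6 to C5 and the mesylate leaves, giving A5, the trans-fused hydroazulen-6-one with the C4 hydroxyl, the isopropyl group and the C10 ethylene ketal.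
- For: decalins of this kind come from cheap, well-understood enantioselective annulation chemistry. The shift is stereospecific (retention at C1, inversion at C5), so the trans fusion follows from the substrate, and two ring sizes change in one step. As a way of making the C1–C5 junction it is at least as secure as the tandem alkylation of the chosen route.
- Against: the migrating C1–C6 bond must be anti-periplanar to the C5–O bond. Worked back from the target configuration, this demands a cis-fused decalin with an equatorial C5 mesylate, so A6 carries three contiguous oxygenated carbons (C4, C5, C6) plus C1, all to be set although C6 is then destroyed. In A5 the C4 hydroxyl is β to the new C6 ketone, so under the same alkoxide both retro-aldol cleavage of C4–C5 and epimerisation of the now acidic C5–H are open. A5 still lacks the C6 alcohol stereocentre, the C8 methyl and the C8=C9 bond.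
- Comparison: the chosen route has no β-hydroxy ketone at any stage (the C4 oxygen is γ to C10), carries C6 as a stereocentre from the first compound, and its ring-size change delivers the finished enone.

Key step: step 10

Remark: enone 1 is taken as a catalogue compound of full enantiomeric purity, and the two C8 epimers that arise in step 4 are carried together because C8 becomes trigonal in 16.

## Route

Step 1
Reactants: 1 (S)-4-(tert-butyldimethylsilyloxy)cyclohex-2-en-1-one
Product: 2 (S)-4-(tert-butyldimethylsilyloxy)-2-iodocyclohex-2-en-1-one
Conditions: I2, pyridine, CH2Cl2, 0 °C → rt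
Reagents that add atoms: iodine, II
Why: α-Iodination of a cyclic enone under amine catalysis (conjugate addition of pyridine, iodination of the enolate, E1cB loss of pyridine); the C6 stereocentre is not part of the sequence and keeps its configuration.

Step 2
Reactants: 2 (S)-4-(tert-butyldimethylsilyloxy)-2-iodocyclohex-2-en-1-one
Product: 3 (S)-4-(tert-butyldimethylsilyloxy)-2-methylcyclohex-2-en-1-one
Conditions: Me4Sn, Pd2(dba)3 (cat.), AsPh3, CuI, NMP, 80 °C
Reagents that add atoms: tetramethylstannane, C[Sn](C)(C)C
Why: Stille coupling of an α-iodo enone, with AsPh3 and CuI to speed the slow methyl transfer; the conditions are neutral, so the γ-hydrogen at the C6 stereocentre is not at risk.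

Step 3
Reactants: 3 (S)-4-(tert-butyldimethylsilyloxy)-2-methylcyclohex-2-en-1-one; 4 ethyl vinyl ether; 5 allyl iodide
Product: 7 (2S,3S,4S)-2-allyl-4-(tert-butyldimethylsilyloxy)-3-(1-ethoxyvinyl)-2-methylcyclohexan-1-one, via lithium enolate 6 (not isolated)
Conditions: 4, t-BuLi, THF, −78 → 0 °C; CuI, −78 → −40 °C; 3, −78 °C; then HMPA, 5, −78 → −20 °C; NH4Cl/NH3 buffer
Reagents that add atoms: ethyl vinyl ether 4, C=COCC; allyl iodide 5, C=CCI
Why: Conjugate addition of a lithium di(1-alkoxyvinyl)cuprate (acyl-anion equivalent) followed by C-alkylation of the regiodefined enolate in the same flask. The cuprate attacks C5 on the face opposite the C6 silyloxy group, and allyl iodide attacks enolate 6 on the face opposite the new C5 substituent, so the C1 allyl and C5 vinyl arms are trans and C1 becomes quaternary with its methyl on the face away from H5.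

Step 4
Reactants: 7 (2S,3S,4S)-2-allyl-4-(tert-butyldimethylsilyloxy)-3-(1-ethoxyvinyl)-2-methylcyclohexan-1-one
Product: 9 (2S,3S,4S)-2-allyl-4-(tert-butyldimethylsilyloxy)-3-(1-ethoxyvinyl)-2,6-dimethylcyclohexan-1-one as the mixture of C6 epimers, via lithium enolate 8 (not isolated)
Conditions: LiN(i-Pr)2, THF, −78 °C; MeI, −78 → 0 °C
Reagents that add atoms: iodomethane, CI
Why: Enolate alkylation; C1 is quaternary, so the amide base can enolise 7 only toward C8, and the configuration of the new methyl-bearing carbon does not matter because it becomes trigonal in 16.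

Step 5
Reactants: 9 (2S,3S,4S)-2-allyl-4-(tert-butyldimethylsilyloxy)-3-(1-ethoxyvinyl)-2,6-dimethylcyclohexan-1-one
Product: 11 (3aS,7S,7aS)-7-(tert-butyldimethylsilyloxy)-3a,5-dimethyloctahydro-1H-indene-1,4-dione (both C5 epimers; trans-fused), via bicyclic enol ether 10 (not isolated)
Conditions: (H2IMes)(PCy3)Cl2Ru=CHPh (second-generation Grubbs catalyst, 5 mol %), toluene, 70 °C; then 10% aq. oxalic acid, THF, 0 °C
Reagents that add atoms: water, O
Why: Enol ether–olefin ring-closing metathesis: the ruthenium alkylidene loads on the allyl group and closes onto the 1,1-disubstituted enol ether across two equatorial arms, giving the trans-fused cyclopentene 10. Mild acid then protonates C3, not C5, and water converts the oxocarbenium ion into the C4 ketone, so the ring-fusion hydrogen is untouched if the contact with acid is kept short and cold.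

Step 6
Reactants: 11 (3aS,7S,7aS)-7-(tert-butyldimethylsilyloxy)-3a,5-dimethyloctahydro-1H-indene-1,4-dione
Product: 12 (1R,3aS,7S,7aS)-7-(tert-butyldimethylsilyloxy)-1-hydroxy-3a,5-dimethyl-1-(propan-2-yl)octahydro-4H-inden-4-one
Conditions: CeCl3 (anhydrous), i-PrMgCl, THF, −78 °C; aq. NH4Cl
Reagents that add atoms: isopropylmagnesium chloride, CC(C)[Mg]Cl
Why: Organocerium 1,2-addition, whose low basicity suppresses enolisation and β-hydride reduction. The reagent should choose the cyclopentanone over the C10 ketone, which is flanked by quaternary C1 and C8(H)Me. It should enter from the face of H5, opposite the axial C1 methyl that is 1,3 to C4, which places the hydroxyl cis to that methyl (4R in target numbering).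

Step 7
Reactants: 12 (1R,3aS,7S,7aS)-7-(tert-butyldimethylsilyloxy)-1-hydroxy-3a,5-dimethyl-1-(propan-2-yl)octahydro-4H-inden-4-one
Product: 13 (1R,3aS,7S,7aS)-1,7-dihydroxy-3a,5-dimethyl-1-(propan-2-yl)octahydro-4H-inden-4-one
Conditions: Bu4NF, THF, 0 °C → rt; aq. NH4Cl
Reagents that add atoms: none
Why: Fluoride cleavage of the secondary silyl ether; neither hydroxyl is β to the ketone, so no retro-aldol path exists, and C5 is no longer enolisable.

Step 8
Reactants: 13 (1R,3aS,7S,7aS)-1,7-dihydroxy-3a,5-dimethyl-1-(propan-2-yl)octahydro-4H-inden-4-one; 14 4-methoxybenzoyl chloride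
Product: 15 (3R,3aS,4S,7aS)-3-hydroxy-6,7a-dimethyl-7-oxo-3-(propan-2-yl)octahydro-1H-inden-4-yl 4-methoxybenzoate
Conditions: 14, Et3N, DMAP (cat.), CH2Cl2, 0 °C → rt
Reagents that add atoms: 4-methoxybenzoyl chloride 14, COc1ccc(cc1)C(Cl)=O
Why: DMAP-catalysed acylation; the equatorial secondary C6 hydroxyl reacts and the tertiary C4 hydroxyl, which is on the opposite face and flanked by isopropyl, does not.

Step 9
Reactants: 15 (3R,3aS,4S,7aS)-3-hydroxy-6,7a-dimethyl-7-oxo-3-(propan-2-yl)octahydro-1H-inden-4-yl 4-methoxybenzoate
Product: 16 (3R,3aS,4S,7aS)-6,7a-dimethyl-3-(propan-2-yl)-3,7-bis(trimethylsilyloxy)-2,3,3a,4,5,7a-hexahydro-1H-inden-4-yl 4-methoxybenzoate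
Conditions: Me3SiOTf, Et3N, CH2Cl2, 0 °C → rt
Reagents that add atoms: trimethylsilyl trifluoromethanesulfonate, C[Si](C)(C)OS(=O)(=O)C(F)(F)F
Why: Soft enolisation (O-silylation, then deprotonation by the amine): C1 is quaternary, so only the C8=C10 enol ether can form and both C8 epimers converge. The same reagent silylates the tertiary hydroxyl, which keeps it away from the zinc and iron reagents of the next step; the aryl ester has no α-hydrogen and is inert.

Step 10
Reactants: 16 (3R,3aS,4S,7aS)-6,7a-dimethyl-3-(propan-2-yl)-3,7-bis(trimethylsilyloxy)-2,3,3a,4,5,7a-hexahydro-1H-inden-4-yl 4-methoxybenzoate; 17 diiodomethane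
Product: 20 (3R,3aS,4S,8aS)-6,8a-dimethyl-8-oxo-3-(propan-2-yl)-3-(trimethylsilyloxy)-1,2,3,3a,4,5,8,8a-octahydroazulen-4-yl 4-methoxybenzoate, via siloxycyclopropane 18 (not isolated), via chloro ketone 19 (not isolated)
Conditions: Et2Zn, 17, CH2Cl2, 0 °C → rt; pyridine, filter, evaporate; FeCl3, pyridine, DMF, 0 °C → rt; aqueous work-up; NaOAc, MeOH, 60 °C
Reagents that add atoms: diiodomethane 17, ICI
Why: The zinc carbenoid EtZnCH2I adds in a concerted syn fashion to the only C=C bond of 16, the electron-rich C8=C10 enol ether, closing the three-membered ring with C8–C9 and C9–C10 formed together (either face serves). FeCl3 then oxidises the siloxycyclopropane by one electron with loss of the silyl group, and the cyclopropyloxy radical breaks the shared C8–C10 bond, because only that scission gives a tertiary radical (at C8) and releases the bicyclic strain; the seven-ring therefore arises by enlargement of the six-ring and not by an end-to-end cyclisation. The C8 radical takes chlorine from a second FeCl3 to give 19, and acetate removes hydrogen chloride through the C9 enolate, the only enolate available since C1 is quaternary, so the alkene ends at C8=C9 in conjugation. The closest known reaction type is the Saegusa–Ito one-carbon enlargement of cyclic trimethylsilyl enol ethers, including α-methyl, tetrasubstituted cases that give β-methyl cycloalkenones. No stereocentre is created: the two cyclopropane carbons are transient and C8 ends trigonal, while C1, C4, C5 and C6 lie outside the reacting bonds. The step needs regioselectivity only (which cyclopropane bond breaks and in which direction hydrogen chloride leaves), and both are fixed by the substrate as described; the C4 silyl ether shields the tertiary oxygen and the weak base should leave the C6 ester in place.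

Step 11
Reactants: 20 (3R,3aS,4S,8aS)-6,8a-dimethyl-8-oxo-3-(propan-2-yl)-3-(trimethylsilyloxy)-1,2,3,3a,4,5,8,8a-octahydroazulen-4-yl 4-methoxybenzoate
Product: 21 (3R,3aS,4S,8aS)-3-hydroxy-6,8a-dimethyl-8-oxo-3-(propan-2-yl)-1,2,3,3a,4,5,8,8a-octahydroazulen-4-yl 4-methoxybenzoate (target)
Conditions: 1 M aq. HCl, THF, 0 °C → rt
Reagents that add atoms: none
Why: Acid-catalysed cleavage of a tertiary trimethylsilyl ether at the Si–O bond; acid is chosen over fluoride or base because a base could deprotonate C7 and expel the C6 ester, while cold dilute acid should neither dehydrate the carbinol nor touch the enone or ester.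

## Compound list

1 | (S)-4-(tert-butyldimethylsilyloxy)cyclohex-2-en-1-one | O=C1C=C[C@@H](O[Si](C)(C)C(C)(C)C)CC1 | starting material
2 | (S)-4-(tert-butyldimethylsilyloxy)-2-iodocyclohex-2-en-1-one | O=C1C(I)=C[C@@H](O[Si](C)(C)C(C)(C)C)CC1 | intermediate
3 | (S)-4-(tert-butyldimethylsilyloxy)-2-methylcyclohex-2-en-1-one | O=C1C(C)=C[C@@H](O[Si](C)(C)C(C)(C)C)CC1 | intermediate
4 | ethyl vinyl ether | CCOC=C | starting material
5 | allyl iodide | C=CCI | starting material
6 | lithium (3S,4S)-4-(tert-butyldimethylsilyloxy)-3-(1-ethoxyvinyl)-2-methylcyclohex-1-en-1-olate | CC(C)(C)[Si](C)(C)O[C@H]1CCC([O-])=C(C)[C@@H]1C(=C)OCC.[Li+] | intermediate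
7 | (2S,3S,4S)-2-allyl-4-(tert-butyldimethylsilyloxy)-3-(1-ethoxyvinyl)-2-methylcyclohexan-1-one | CC(C)(C)[Si](C)(C)O[C@H]1CCC(=O)[C@@](C)(CC=C)[C@@H]1C(=C)OCC | intermediate
8 | lithium (4S,5S,6S)-6-allyl-4-(tert-butyldimethylsilyloxy)-5-(1-ethoxyvinyl)-6-methylcyclohex-1-en-1-olate | CC(C)(C)[Si](C)(C)O[C@H]1CC=C([O-])[C@@](C)(CC=C)[C@@H]1C(=C)OCC.[Li+] | intermediate
9 | (2S,3S,4S)-2-allyl-4-(tert-butyldimethylsilyloxy)-3-(1-ethoxyvinyl)-2,6-dimethylcyclohexan-1-one (C6 epimers) | CC(C)(C)[Si](C)(C)O[C@H]1CC(C)C(=O)[C@@](C)(CC=C)[C@@H]1C(=C)OCC | intermediate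
10 | (3aS,7S,7aS)-7-(tert-butyldimethylsilyloxy)-1-ethoxy-3a,5-dimethyl-3,3a,5,6,7,7a-hexahydro-4H-inden-4-one (C5 epimers) | CC(C)(C)[Si](C)(C)O[C@H]1CC(C)C(=O)[C@@]2(C)CC=C(OCC)[C@H]12 | intermediate
11 | (3aS,7S,7aS)-7-(tert-butyldimethylsilyloxy)-3a,5-dimethyloctahydro-1H-indene-1,4-dione (C5 epimers) | CC(C)(C)[Si](C)(C)O[C@H]1CC(C)C(=O)[C@@]2(C)CCC(=O)[C@H]12 | intermediate
12 | (1R,3aS,7S,7aS)-7-(tert-butyldimethylsilyloxy)-1-hydroxy-3a,5-dimethyl-1-(propan-2-yl)octahydro-4H-inden-4-one (C5 epimers) | CC(C)(C)[Si](C)(C)O[C@H]1CC(C)C(=O)[C@@]2(C)CC[C@@](O)(C(C)C)[C@H]12 | intermediate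
13 | (1R,3aS,7S,7aS)-1,7-dihydroxy-3a,5-dimethyl-1-(propan-2-yl)octahydro-4H-inden-4-one (C5 epimers) | O[C@H]1CC(C)C(=O)[C@@]2(C)CC[C@@](O)(C(C)C)[C@H]12 | intermediate
14 | 4-methoxybenzoyl chloride | COc1ccc(cc1)C(Cl)=O | starting material
15 | (3R,3aS,4S,7aS)-3-hydroxy-6,7a-dimethyl-7-oxo-3-(propan-2-yl)octahydro-1H-inden-4-yl 4-methoxybenzoate (C6 epimers) | COc1ccc(cc1)C(=O)O[C@H]1CC(C)C(=O)[C@@]2(C)CC[C@@](O)(C(C)C)[C@H]12 | intermediate
16 | (3R,3aS,4S,7aS)-6,7a-dimethyl-3-(propan-2-yl)-3,7-bis(trimethylsilyloxy)-2,3,3a,4,5,7a-hexahydro-1H-inden-4-yl 4-methoxybenzoate | COc1ccc(cc1)C(=O)O[C@H]1CC(C)=C(O[Si](C)(C)C)[C@@]2(C)CC[C@@](O[Si](C)(C)C)(C(C)C)[C@H]12 | intermediate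
17 | diiodomethane | ICI | starting material
18 | siloxycyclopropane: 16 with a CH2 bridge (C9) across C8 and C10, cyclopropane face not defined | COc1ccc(cc1)C(=O)O[C@H]1CC2(C)CC2(O[Si](C)(C)C)[C@@]3(C)CC[C@@](O[Si](C)(C)C)(C(C)C)[C@H]13 | intermediate
19 | (3R,3aS,4S,8aS)-6-chloro-6,8a-dimethyl-8-oxo-3-(propan-2-yl)-3-(trimethylsilyloxy)decahydroazulen-4-yl 4-methoxybenzoate (C6 epimers) | COc1ccc(cc1)C(=O)O[C@H]1CC(C)(Cl)CC(=O)[C@@]2(C)CC[C@@](O[Si](C)(C)C)(C(C)C)[C@H]12 | intermediate
20 | (3R,3aS,4S,8aS)-6,8a-dimethyl-8-oxo-3-(propan-2-yl)-3-(trimethylsilyloxy)-1,2,3,3a,4,5,8,8a-octahydroazulen-4-yl 4-methoxybenzoate | COc1ccc(cc1)C(=O)O[C@H]1CC(C)=CC(=O)[C@@]2(C)CC[C@@](O[Si](C)(C)C)(C(C)C)[C@H]12 | intermediate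
21 | (3R,3aS,4S,8aS)-3-hydroxy-6,8a-dimethyl-8-oxo-3-(propan-2-yl)-1,2,3,3a,4,5,8,8a-octahydroazulen-4-yl 4-methoxybenzoate | COc1ccc(C(=O)O[C@H]2CC(C)=CC(=O)[C@@]3(C)CC[C@@](O)(C(C)C)[C@H]23)cc1 | target

## Step count and least certain steps

Total: 11 steps. Longest linear sequence: 11 steps, from 1 to 21; compounds 4, 5, 14 and 17 enter as bought.

**Step 10 (key step).** Two processes are most likely to fail. The first is slow carbenoid transfer to a tetrasubstituted enol ether that is shielded on one side by the quaternary C1, with the zinc iodide formed stripping the enol silyl group in competition. The second is loss of hydrogen chloride in an unconjugated direction, or onward loss of the C6 ester through C7 deprotonation, during the final base treatment.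
Fallback, from 16 back to 20: dibromocarbene (CHBr3, KOt-Bu, pentane, −30 °C) is a far more electrophilic carbene than the zinc carbenoid and should add to the enol ether of 16 to give the 9,9-dibromo siloxycyclopropane F1. On warming in toluene this should open, by loss of bromide and of the silyl group, to the ring-enlarged 9-bromo enone F2, which already has the C8=C9 bond, so no separate elimination is needed. Palladium-catalysed formate hydrogenolysis of the vinylic C9–Br bond (Pd(OAc)2, PPh3, HCO2H, Bu3N, DMF, 60 °C) should then give 20.

**Step 3.** The conjugate addition is the secure half. What is most likely to go wrong is sluggish C-allylation of the crowded, tetrasubstituted copper/lithium enolate 6, which allows proton transfer to C8 of the product and hence over-allylation, or O-allylation.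
Fallback, from 3 back to 7: after the same cuprate addition to 3 the enolate is trapped on oxygen with allyl chloroformate to give the allyl enol carbonate F3. Zerovalent palladium (Pd(PPh3)4, THF, rt) should then effect decarboxylative allylation (Tsuji allylation), which regenerates the same enolate as an ion pair with the allylpalladium cation and joins C1 to allyl on the face away from the C5 substituent, giving 7.

**Step 5.** Two processes threaten it: trapping of the ruthenium carbene by the electron-rich alkoxy alkene before ring closure, and loss of the trans ring fusion, either by migration of the enol ether double bond toward C5 or by acid-catalysed enolisation of the C4 ketone, which prefers the cis fusion at equilibrium.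
Fallback, from 9 back to 11: the ethoxyvinyl group of 9 is hydrolysed first (aq. oxalic acid) to the methyl ketone F4, in which C5 sits in its stable equatorial arrangement. Kinetic deprotonation of the acetyl methyl group (LiN(i-Pr)2, Et3SiCl, THF, −78 °C) gives the triethylsilyl enol ether F5. Ring-closing metathesis of this silyl enol ether with the second-generation Grubbs catalyst (H2IMes)(PCy3)Cl2Ru=CHPh, a documented way to five-membered cyclic silyl enol ethers, gives F6. The silyl enol ether is cleaved with buffered dilute acid to 11.

**Step 6.** The likely failures are enolisation of the cyclopentanone or hydride transfer from the branched reagent in place of addition, and, less likely, competing attack at C10.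
Fallback, from 11 back to 12: isopropenylmagnesium bromide with CeCl3 is an sp2 nucleophile that is smaller and has no hydride to transfer. It should add to the C4 ketone of 11 from the same face to give the isopropenyl carbinol F7. Hydrogenation of the 1,1-disubstituted alkene (H2, PtO2, EtOAc) then gives 12.

## Further compounds

F1 | step 10 | 9,9-dibromo analogue of siloxycyclopropane 18 (CBr2 bridging C8 and C10), cyclopropane face not defined | COc1ccc(cc1)C(=O)O[C@H]1CC2(C)C(Br)(Br)C2(O[Si](C)(C)C)[C@@]3(C)CC[C@@](O[Si](C)(C)C)(C(C)C)[C@H]13
F2 | step 10 | (3R,3aS,4S,8aS)-7-bromo-6,8a-dimethyl-8-oxo-3-(propan-2-yl)-3-(trimethylsilyloxy)-1,2,3,3a,4,5,8,8a-octahydroazulen-4-yl 4-methoxybenzoate | COc1ccc(cc1)C(=O)O[C@H]1CC(C)=C(Br)C(=O)[C@@]2(C)CC[C@@](O[Si](C)(C)C)(C(C)C)[C@H]12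
F3 | step 3 | allyl (3S,4S)-4-(tert-butyldimethylsilyloxy)-3-(1-ethoxyvinyl)-2-methylcyclohex-1-en-1-yl carbonate | CC(C)(C)[Si](C)(C)O[C@H]1CCC(OC(=O)OCC=C)=C(C)[C@@H]1C(=C)OCC
F4 | step 5 | (2S,3S,4S)-3-acetyl-2-allyl-4-(tert-butyldimethylsilyloxy)-2,6-dimethylcyclohexan-1-one (C6 epimers) | CC(C)(C)[Si](C)(C)O[C@H]1CC(C)C(=O)[C@@](C)(CC=C)[C@@H]1C(C)=O
F5 | step 5 | (2S,3S,4S)-2-allyl-4-(tert-butyldimethylsilyloxy)-2,6-dimethyl-3-[1-(triethylsilyloxy)vinyl]cyclohexan-1-one (C6 epimers) | CC(C)(C)[Si](C)(C)O[C@H]1CC(C)C(=O)[C@@](C)(CC=C)[C@@H]1C(=C)O[Si](CC)(CC)CC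
F6 | step 5 | (3aS,7S,7aS)-7-(tert-butyldimethylsilyloxy)-3a,5-dimethyl-1-(triethylsilyloxy)-3,3a,5,6,7,7a-hexahydro-4H-inden-4-one (C5 epimers) | CC(C)(C)[Si](C)(C)O[C@H]1CC(C)C(=O)[C@@]2(C)CC=C(O[Si](CC)(CC)CC)[C@H]12
F7 | step 6 | (1S,3aS,7S,7aS)-7-(tert-butyldimethylsilyloxy)-1-hydroxy-3a,5-dimethyl-1-(prop-1-en-2-yl)octahydro-4H-inden-4-one (C5 epimers) | CC(C)(C)[Si](C)(C)O[C@H]1CC(C)C(=O)[C@@]2(C)CC[C@@](O)(C(C)=C)[C@H]12
A1 | alternative 1 | (8aR)-4-methoxy-6-methyl-3,8a-dihydroazulen-1(2H)-one | O=C1CCC2=C(OC)C=C(C)C=C[C@@H]12
A2 | alternative 1 | 1-diazo-4-(2-methoxy-4-methylphenyl)butan-2-one | COc1cc(C)ccc1CCC(=O)C=[N+]=[N-]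
A3 | alternative 2 | (1R,3aS,8S,8aS)-8-(tert-butyldimethylsilyloxy)-1-hydroxy-3a-methyl-1-(propan-2-yl)octahydroazulen-4(1H)-one | CC(C)(C)[Si](C)(C)O[C@H]1CCCC(=O)[C@@]2(C)CC[C@@](O)(C(C)C)[C@H]12
A4 | alternative 2 | (2S,3S,4S)-4-(tert-butyldimethylsilyloxy)-2-(2-iodoethyl)-2-methyl-3-(2-methylpropanoyl)cycloheptan-1-one | CC(C)(C)[Si](C)(C)O[C@H]1CCCC(=O)[C@@](C)(CCI)[C@@H]1C(=O)C(C)C
A5 | alternative 3 | trans-fused hydroazulen-6-one with C4 hydroxyl, C4 isopropyl and C10 ethylene ketal (target atom numbering) | O=C1CCCC2(OCCO2)[C@@]3(C)CC[C@@](O)(C(C)C)[C@H]13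
A6 | alternative 3 | cis-fused decalin (target atom numbering, C1–C6 fusion): 4,6-dihydroxy-1-methyl-4-(propan-2-yl)-10,10-(ethylenedioxy)decalin 5-methanesulfonate | CS(=O)(=O)O[C@H]1[C@](O)(C(C)C)CC[C@]2(C)C3(OCCO3)CCC[C@]12O
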